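Ring A is cut across C2–C3 and C5–C10 (labdane numbering). The key step exploits the quaternary C10 flanked by oxygenated C9 and the C1–C2 ethano bridge, a pattern hidden in 2,3-dimethyl-4,5-dihydrofuran, whose oxygen ends as the C9 hydroxyl. Its acylative opening gives a Z γ-iodo enol ester; iodine–lithium exchange then lets C2 attack the ester carbon C3 through a six-membered ring, the expelled C9/C10 enolate adds 6-endo to C5 of the new enone, and iodomethane completes the C4 gem-dimethyl group. The enol-ester C–O bond is thus a temporary tether. Ring B, C8 and C9 arise later by a hydrogen-atom-transfer radical cyclization onto the C9 ketone.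

Key step: step 6

Remark: skeletal atoms are named by labdane numbering throughout. The key step is not enantioselective, so compounds 14 and 15 are racemic (drawn as the enantiomer carried forward) and the single enantiomer is secured by the camphanate resolution of steps 8 and 9.

Step 1
Reactants: 1 pent-4-enal; 2 ethyl 2-(triphenylphosphoranylidene)propanoate
Product: 3 ethyl (2E)-2-methylhepta-2,6-dienoate
Conditions: CH2Cl2, 25 °C
Reagents that add atoms: none
Why: Wittig olefination with a stabilized ylide should give the E trisubstituted enoate selectively, which sets the C4=C5 geometry with C3 as the ester carbon.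

Step 2
Reactants: 3 ethyl (2E)-2-methylhepta-2,6-dienoate
Product: 4 (2E)-2-methylhepta-2,6-dienoic acid
Conditions: LiOH, THF/H2O, 25 °C; then aq HCl
Reagents that add atoms: lithium hydroxide ([Li+].[OH-])
Why: Ester saponification (acyl substitution by hydroxide) should leave both alkenes untouched.

Step 3
Reactants: 4 (2E)-2-methylhepta-2,6-dienoic acid
Product: 5 (2E)-2-methylhepta-2,6-dienoyl chloride
Conditions: (COCl)2, N,N-dimethylformamide (cat.), CH2Cl2, 0 → 25 °C
Reagents that add atoms: oxalyl chloride (ClC(=O)C(Cl)=O)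
Why: Vilsmeier-type activation with oxalyl chloride converts the acid into the acid chloride under neutral conditions that should preserve the E geometry.

Step 4
Reactants: 6 3-methyloxolan-2-one (α-methyl-γ-butyrolactone, racemic)
Product: 8 2,3-dimethyl-4,5-dihydrofuran, via lactol 7 (not isolated)
Conditions: MeLi (1.0 equiv), Et2O, −78 °C; H2O; then p-toluenesulfonic acid (cat.), distil
Reagents that add atoms: methyllithium ([Li]C)
Why: Mono-addition of an organolithium to a γ-lactone should stop at the lactolate at low temperature, and acid-catalysed dehydration of the hemiketal gives the more substituted endocyclic enol ether, whose ring fixes the C9 oxygen cis to the future C1–C2 chain.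

Step 5
Reactants: 5 (2E)-2-methylhepta-2,6-dienoyl chloride; 8 2,3-dimethyl-4,5-dihydrofuran
Product: 10 (2Z)-5-iodo-3-methylpent-2-en-2-yl (2E)-2-methylhepta-2,6-dienoate, via acyl iodide 9 (not isolated)
Conditions: NaI, MeCN, 0 °C; then 8, −20 → 0 °C
Reagents that add atoms: sodium iodide ([Na+].[I-])
Why: Ether cleavage by an acyl iodide formed by halide exchange: O-acylation of the ring oxygen and SN2 attack of iodide on the O–CH2 carbon open the dihydrofuran, so the acyloxy group is necessarily cis (Z) to the iodoethyl chain.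

Step 6
Reactants: 10 (2Z)-5-iodo-3-methylpent-2-en-2-yl (2E)-2-methylhepta-2,6-dienoate
Product: 14 rac-(3S,4S)-4-acetyl-3-(but-3-en-1-yl)-2,2,4-trimethylcyclohexan-1-one, via alkyllithium 11 (not isolated), via enolate enone 12 (not isolated), via cyclic enolate 13 (not isolated)
Conditions: t-BuLi (2.0 equiv), Et2O/pentane, −78 °C, high dilution; then THF, N,N′-dimethylpropyleneurea (DMPU), −78 → −20 °C; then MeI, −78 → 0 °C
Reagents that add atoms: iodomethane (CI)
Why: Proposed new method: iodine–lithium exchange at C2 should outrun any carbonyl addition, and the primary alkyllithium 11 then adds 6-exo-trig to the ester carbonyl C3 through a six-membered ring (possible only because the Z enol ester holds the acyloxy group cis to the lithioethyl chain), which forms C2–C3 and, on collapse of the tetrahedral alkoxide, expels the regiodefined tetrasubstituted C9/C10 lithium enolate 12, so that the enol-ester C–O bond acts as a tether cleaved while it delivers the acyl carbon. The closest known reaction types are the Parham-type cyclization of exchange-derived organolithiums onto carboxylic esters, the O-to-C acyl transfer of the Baker–Venkataraman rearrangement and the enolate-plus-unsaturated-acyl Michael step of carbene-catalysed enol ester rearrangements. Ring A is then closed by a 6-(enolexo)-endo-trig Michael addition of C10 to C5 of the new E 2-methyl enone, which forms C5–C10 and gives the C3/C4 enolate 13 regiospecifically; iodomethane traps it at C4, where no stereocentre arises because the two methyl groups are equivalent. C5 and C10 are set relative to each other in a chair-like transition state in which the E enone geometry places the butenyl chain pseudo-equatorial and the bulky solvated enolate carbon C9 should also sit pseudo-equatorial with the C10 methyl axial, giving the trans (diequatorial) C5-butenyl/C10-acetyl relationship required for the trans-decalin; the product is racemic. The step needs chemoselectivity (exchange before addition, no intermolecular aldol or enolate scrambling) and this diastereoselectivity, which high dilution, low temperature and DMPU (disfavouring a lithium-chelated transition state with an axial enolate) are meant to secure.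

Step 7
Reactants: 14 rac-(3S,4S)-4-acetyl-3-(but-3-en-1-yl)-2,2,4-trimethylcyclohexan-1-one
Product: 15 rac-1-[(1S,2S,4S)-2-(but-3-en-1-yl)-4-hydroxy-1,3,3-trimethylcyclohexyl]ethan-1-one
Conditions: NaBH4, MeOH/CH2Cl2, −40 → −20 °C
Reagents that add atoms: none
Why: Borohydride reduction should be chemoselective for the cyclohexanone C3 over the acetyl group on the quaternary carbon, and hydride attack from the α face (anti to the C10 methyl and the C5 chain) should give the 3β-alcohol.

Step 8
Reactants: 15 rac-1-[(1S,2S,4S)-2-(but-3-en-1-yl)-4-hydroxy-1,3,3-trimethylcyclohexyl]ethan-1-one; 16 (1S,4R)-camphanic chloride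
Product: 17 (1S,3S,4S)-4-acetyl-3-(but-3-en-1-yl)-2,2,4-trimethylcyclohexyl (1S,4R)-camphanate
Conditions: Et3N, 4-(dimethylamino)pyridine (cat.), CH2Cl2, 25 °C; separation of the two diastereomers by chromatography or crystallization
Reagents that add atoms: none
Why: Classical resolution by acylation with an enantiopure acid chloride: the two diastereomeric camphanates should be separable, and the one derived from the (1S,2S,4S)-alcohol (to be assigned by X-ray analysis) is carried on.

Step 9
Reactants: 17 (1S,3S,4S)-4-acetyl-3-(but-3-en-1-yl)-2,2,4-trimethylcyclohexyl (1S,4R)-camphanate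
Product: 18 1-[(1S,2S,4S)-2-(but-3-en-1-yl)-4-hydroxy-1,3,3-trimethylcyclohexyl]ethan-1-one (single enantiomer)
Conditions: KOH, MeOH/H2O, 60 °C; then aq HCl
Reagents that add atoms: none
Why: Ester saponification should return the enantiopure alcohol, since none of its three stereocentres is epimerizable under base.

Step 10
Reactants: 18 1-[(1S,2S,4S)-2-(but-3-en-1-yl)-4-hydroxy-1,3,3-trimethylcyclohexyl]ethan-1-one; 19 3-(bromomethyl)furan
Product: 20 1-[(1S,2S,4S)-2-(but-3-en-1-yl)-4-hydroxy-1,3,3-trimethylcyclohexyl]-3-(furan-3-yl)propan-1-one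
Conditions: LiN(iPr)2 (2.2 equiv), THF, −78 °C; then 19, −78 → −30 °C; H2O
Reagents that add atoms: none
Why: Enolate alkylation: the dianion (alkoxide plus the only possible ketone enolate, at the acetyl methyl, because C10 is quaternary) should be C-alkylated by the reactive furylmethyl bromide, installing C12 and the furan that masks the butenolide.

Step 11
Reactants: 20 1-[(1S,2S,4S)-2-(but-3-en-1-yl)-4-hydroxy-1,3,3-trimethylcyclohexyl]-3-(furan-3-yl)propan-1-one
Product: 21 (1S,3S,4S)-3-(but-3-en-1-yl)-4-[3-(furan-3-yl)propanoyl]-2,2,4-trimethylcyclohexyl acetate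
Conditions: Ac2O, 4-(dimethylamino)pyridine (cat.), pyridine, 25 °C
Reagents that add atoms: acetic anhydride (CC(=O)OC(C)=O)
Why: Nucleophile-catalysed acylation of the secondary C3 alcohol installs the acetate of the target before the radical step, so that no second carbonyl competes there.

Step 12
Reactants: 21 (1S,3S,4S)-3-(but-3-en-1-yl)-4-[3-(furan-3-yl)propanoyl]-2,2,4-trimethylcyclohexyl acetate
Product: 22 (2S,4aS,5R,6R,8aS)-5-[2-(furan-3-yl)ethyl]-5-hydroxy-1,1,4a,6-tetramethyldecahydronaphthalen-2-yl acetate (3β-acetoxy-15,16-epoxylabda-13(16),14-dien-9α-ol)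
Conditions: Fe(acac)3 (20 mol %), PhSiH3, EtOH, 60 °C
Reagents that add atoms: none
Why: Mukaiyama-type hydrogen-atom-transfer radical cyclization of an alkene-tethered ketone: Markovnikov H-atom transfer to the terminal alkene gives the secondary C8 radical, which should close ring B 6-exo onto the C9 carbonyl through a chair held by the trans C5/C10 arrangement, with the C8 methyl and the C9 side chain equatorial and the oxygen axial (anti to the C10 methyl), setting 8R and 9R.

Step 13
Reactants: 22 (2S,4aS,5R,6R,8aS)-5-[2-(furan-3-yl)ethyl]-5-hydroxy-1,1,4a,6-tetramethyldecahydronaphthalen-2-yl acetate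
Product: 24 (2S,4aS,5R,6R,8aS)-5-hydroxy-5-[2-(2-hydroxy-5-oxo-2,5-dihydrofuran-3-yl)ethyl]-1,1,4a,6-tetramethyldecahydronaphthalen-2-yl acetate (lactol epimers), via endoperoxide 23 (not isolated)
Conditions: O2, visible light, 5,10,15,20-tetraphenylporphyrin (cat.), iPr2NEt, CH2Cl2, −78 °C
Reagents that add atoms: dioxygen (O=O)
Why: Singlet-oxygen [4+2] cycloaddition to the 3-alkylfuran gives endoperoxide 23, and the hindered amine should remove the less hindered proton at C15, so that the endoperoxide opens regioselectively to the 16-hydroxy-15,16-olide.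

Step 14
Reactants: 24 (2S,4aS,5R,6R,8aS)-5-hydroxy-5-[2-(2-hydroxy-5-oxo-2,5-dihydrofuran-3-yl)ethyl]-1,1,4a,6-tetramethyldecahydronaphthalen-2-yl acetate
Product: 26 (2S,4aS,5R,6R,8aS)-5-hydroxy-1,1,4a,6-tetramethyl-5-[2-(5-oxo-2,5-dihydrofuran-3-yl)ethyl]decahydronaphthalen-2-yl acetate (target), via hydroxy acid 25 (not isolated)
Conditions: NaBH4, EtOH, 0 °C; then aq HCl
Reagents that add atoms: none
Why: Borohydride reduction of the masked C16 aldehyde (open form of the lactol) gives the cis hydroxy acid, which should lactonize on acidification to the β-substituted butenolide while the acetate and the tertiary alcohol stay intact.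

Compound list
1 | pent-4-enal | C=CCCC=O | starting material
2 | ethyl 2-(triphenylphosphoranylidene)propanoate | CCOC(=O)C(C)=P(c1ccccc1)(c1ccccc1)c1ccccc1 | starting material
3 | ethyl (2E)-2-methylhepta-2,6-dienoate | CCOC(=O)/C(C)=C/CCC=C | intermediate
4 | (2E)-2-methylhepta-2,6-dienoic acid | OC(=O)/C(C)=C/CCC=C | intermediate
5 | (2E)-2-methylhepta-2,6-dienoyl chloride | ClC(=O)/C(C)=C/CCC=C | intermediate
6 | 3-methyloxolan-2-one (α-methyl-γ-butyrolactone, racemic) | CC1CCOC1=O | starting material
7 | 2,3-dimethyloxolan-2-ol (lactol, diastereomer mixture) | CC1CCOC1(C)O | intermediate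
8 | 2,3-dimethyl-4,5-dihydrofuran | CC1=C(C)CCO1 | intermediate
9 | (2E)-2-methylhepta-2,6-dienoyl iodide | IC(=O)/C(C)=C/CCC=C | intermediate
10 | (2Z)-5-iodo-3-methylpent-2-en-2-yl (2E)-2-methylhepta-2,6-dienoate | C/C(OC(=O)/C(C)=C/CCC=C)=C(\C)CCI | intermediate
11 | (3Z)-3-methyl-4-{[(2E)-2-methylhepta-2,6-dienoyl]oxy}pent-3-en-1-yllithium | C/C(OC(=O)/C(C)=C/CCC=C)=C(\C)CC[Li] | intermediate
12 | lithium (2Z,7E)-3,7-dimethyl-6-oxododeca-2,7,11-trien-2-olate | C/C(O[Li])=C(\C)CCC(=O)/C(C)=C/CCC=C | intermediate
13 | lithium 4-acetyl-3-(but-3-en-1-yl)-2,4-dimethylcyclohex-1-en-1-olate (butenyl and acetyl trans, racemic) | [Li]OC1=C(C)[C@H](CCC=C)[C@@](C)(C(C)=O)CC1 | intermediate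
14 | rac-(3S,4S)-4-acetyl-3-(but-3-en-1-yl)-2,2,4-trimethylcyclohexan-1-one | O=C1CC[C@@](C(C)=O)(C)[C@@H](CCC=C)C1(C)C | intermediate
15 | rac-1-[(1S,2S,4S)-2-(but-3-en-1-yl)-4-hydroxy-1,3,3-trimethylcyclohexyl]ethan-1-one | O[C@H]1CC[C@@](C(C)=O)(C)[C@@H](CCC=C)C1(C)C | intermediate
16 | (1S,4R)-4,7,7-trimethyl-3-oxo-2-oxabicyclo[2.2.1]heptane-1-carbonyl chloride ((1S)-camphanic chloride) | ClC(=O)[C@@]12CC[C@@](C)(C(=O)O1)C2(C)C | starting material
17 | (1S,3S,4S)-4-acetyl-3-(but-3-en-1-yl)-2,2,4-trimethylcyclohexyl (1S,4R)-camphanate | O=C(O[C@H]1CC[C@@](C(C)=O)(C)[C@@H](CCC=C)C1(C)C)[C@@]12CC[C@@](C)(C(=O)O1)C2(C)C | intermediate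
18 | 1-[(1S,2S,4S)-2-(but-3-en-1-yl)-4-hydroxy-1,3,3-trimethylcyclohexyl]ethan-1-one (single enantiomer) | O[C@H]1CC[C@@](C(C)=O)(C)[C@@H](CCC=C)C1(C)C | intermediate
19 | 3-(bromomethyl)furan | BrCc1ccoc1 | starting material
20 | 1-[(1S,2S,4S)-2-(but-3-en-1-yl)-4-hydroxy-1,3,3-trimethylcyclohexyl]-3-(furan-3-yl)propan-1-one | O[C@H]1CC[C@@](C(=O)CCc2ccoc2)(C)[C@@H](CCC=C)C1(C)C | intermediate
21 | (1S,3S,4S)-3-(but-3-en-1-yl)-4-[3-(furan-3-yl)propanoyl]-2,2,4-trimethylcyclohexyl acetate | CC(=O)O[C@H]1CC[C@@](C(=O)CCc2ccoc2)(C)[C@@H](CCC=C)C1(C)C | intermediate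
22 | (2S,4aS,5R,6R,8aS)-5-[2-(furan-3-yl)ethyl]-5-hydroxy-1,1,4a,6-tetramethyldecahydronaphthalen-2-yl acetate | CC(=O)O[C@H]1CC[C@@]2(C)[C@@H](CC[C@@H](C)[C@]2(O)CCc2ccoc2)C1(C)C | intermediate
23 | furan 2,5-endoperoxide of 22 (2,3,7-trioxabicyclo[2.2.1]hept-5-ene carrying the decalinylethyl group at C5) | CC(=O)O[C@H]1CC[C@@]2(C)[C@@H](CC[C@@H](C)[C@]2(O)CCC2=CC3OOC2O3)C1(C)C | intermediate
24 | (2S,4aS,5R,6R,8aS)-5-hydroxy-5-[2-(2-hydroxy-5-oxo-2,5-dihydrofuran-3-yl)ethyl]-1,1,4a,6-tetramethyldecahydronaphthalen-2-yl acetate (lactol epimers) | CC(=O)O[C@H]1CC[C@@]2(C)[C@@H](CC[C@@H](C)[C@]2(O)CCC2=CC(=O)OC2O)C1(C)C | intermediate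
25 | (2Z)-4-hydroxybut-2-enoic acid carrying at C3 the 2-(decalinyl)ethyl group of 26 (ring-opened hydroxy acid) | CC(=O)O[C@H]1CC[C@@]2(C)[C@@H](CC[C@@H](C)[C@]2(O)CC/C(CO)=C/C(O)=O)C1(C)C | intermediate
26 | (2S,4aS,5R,6R,8aS)-5-hydroxy-1,1,4a,6-tetramethyl-5-[2-(5-oxo-2,5-dihydrofuran-3-yl)ethyl]decahydronaphthalen-2-yl acetate (3β-acetoxy-9α-hydroxylabd-13-en-15,16-olide) | CC(=O)O[C@H]1CC[C@@]2(C)[C@@H](CC[C@@H](C)[C@]2(O)CCC2=CC(=O)OC2)C1(C)C | target

Total step count: 14. Longest linear sequence: 13 steps (steps 1–3 and 5–14).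

Steps most likely to fail

Step 6 (key step, proposed new method). The organolithium may add intermolecularly, the enolates may exchange protons before ring closure (leading to over-methylation), or the Michael closure may lose facial selectivity and give the cis C5/C10 isomer. The fallback uses known reactions, sets out from 8 and 5 and returns at 14. Dihydrofuran 8 is cleaved with Me3SiCl/NaI in MeCN and hydrolysed to 5-iodo-3-methylpentan-2-one F1. Zinc insertion (Zn dust, LiCl, THF) followed by Pd(PPh3)4-catalysed Negishi acylation with acid chloride 5 gives (7E)-3,7-dimethyldodeca-7,11-diene-2,6-dione F2. Catalytic t-BuOK in t-BuOH/THF effects the 6-endo intramolecular Michael addition under thermodynamic control to rac-(3S,4S)-4-acetyl-3-(but-3-en-1-yl)-2,4-dimethylcyclohexan-1-one F3, which is separated from its cis isomer. Methylation of the more substituted enolate (t-BuOK, MeI, t-BuOH) then gives 14.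

Step 12. The C8 radical may be reduced before it cyclizes, or attack on the C9 carbonyl may occur with poor facial selectivity, placing the side chain axial. The fallback sets out from 21 and returns at 22. Wacker oxidation (PdCl2, CuCl, O2, DMF/H2O) gives (1S,3S,4S)-4-[3-(furan-3-yl)propanoyl]-2,2,4-trimethyl-3-(3-oxobutyl)cyclohexyl acetate F4. Intramolecular McMurry coupling (TiCl3, Zn–Cu couple, DME, reflux) gives the tetrasubstituted C8=C9 alkene 3β-acetoxy-15,16-epoxylabda-8,13(16),14-triene F5. Epoxidation (mCPBA, NaHCO3, CH2Cl2, −40 °C) from the α face opposite the C10 methyl gives 3β-acetoxy-8α,9α:15,16-diepoxylabda-13(16),14-diene F6. LiAlH4 in refluxing THF opens the epoxide trans-diaxially at C8 (Fürst–Plattner rule; 9α-OH, 8β-H) and cleaves the acetate to 15,16-epoxylabda-13(16),14-diene-3β,9α-diol F7. Ac2O in pyridine re-acetylates only the secondary C3 hydroxyl and gives 22.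

Step 5. The electron-rich enol ether may undergo C-acylation or acid-induced oligomerization instead of O-acylation and ring opening. The fallback sets out from 5 and returns at 10. The same in situ acyl iodide (NaI, MeCN) opens commercially available 1-(1-methylcyclopropyl)ethan-1-one F8 by homoconjugate (cyclopropylcarbinyl-to-homoallyl) addition, in analogy to the silyl iodide opening of cyclopropyl ketones. This gives 10 together with its enol-ester geometric isomer (2E)-5-iodo-3-methylpent-2-en-2-yl (2E)-2-methylhepta-2,6-dienoate F9, from which 10 is separated by chromatography.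

Further compounds
F1 | step 6 | 5-iodo-3-methylpentan-2-one | CC(=O)C(C)CCI
F2 | step 6 | (7E)-3,7-dimethyldodeca-7,11-diene-2,6-dione | CC(=O)C(C)CCC(=O)/C(C)=C/CCC=C
F3 | step 6 | rac-(3S,4S)-4-acetyl-3-(but-3-en-1-yl)-2,4-dimethylcyclohexan-1-one (epimers at C2) | O=C1C(C)[C@H](CCC=C)[C@@](C)(C(C)=O)CC1
F4 | step 12 | (1S,3S,4S)-4-[3-(furan-3-yl)propanoyl]-2,2,4-trimethyl-3-(3-oxobutyl)cyclohexyl acetate | CC(=O)O[C@H]1CC[C@@](C(=O)CCc2ccoc2)(C)[C@@H](CCC(C)=O)C1(C)C
F5 | step 12 | 3β-acetoxy-15,16-epoxylabda-8,13(16),14-triene | CC(=O)O[C@H]1CC[C@@]2(C)[C@@H](CCC(C)=C2CCc2ccoc2)C1(C)C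
F6 | step 12 | 3β-acetoxy-8α,9α:15,16-diepoxylabda-13(16),14-diene | CC(=O)O[C@H]1CC[C@@]2(C)[C@@H](CC[C@@]3(C)O[C@@]23CCc2ccoc2)C1(C)C
F7 | step 12 | 15,16-epoxylabda-13(16),14-diene-3β,9α-diol | O[C@H]1CC[C@@]2(C)[C@@H](CC[C@@H](C)[C@]2(O)CCc2ccoc2)C1(C)C
F8 | step 5 | 1-(1-methylcyclopropyl)ethan-1-one | CC(=O)C1(C)CC1
F9 | step 5 | (2E)-5-iodo-3-methylpent-2-en-2-yl (2E)-2-methylhepta-2,6-dienoate | C/C(OC(=O)/C(C)=C/CCC=C)=C(/C)CCI
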